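**Retrosynthetic overview**
1. Violacene (11) ⇐ Markovnikov, anti addition of BrCl to the exocyclic alkene of allylic chloride 10, which sets C(Cl)(CH2Br) last.
2. 10 ⇐ SN2 chlorination (inversion) of allylic alcohol 9 ⇐ CBS reduction of exo-methylene enone 8, so the secondary C–Cl is set while its neighbour is still sp2.
3. 8 ⇐ regiospecific α-methylenation of silyl enol ether 7 ⇐ Takai chloro-olefination of aldehyde 6.
4. The only ring is formed by a catalytic enantioselective Diels–Alder of (Z)-3-chloro-2-methylacrolein (3) with 2-silyloxybutadiene (5), which sets the quaternary carbon and the adjacent C–Cl (cis).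
5. 3 comes from propargyl alcohol (1); 5 comes from methyl vinyl ketone (4).

Assumptions: the SMILES is read as (1R,2S,4R,5R)-violacene, with the three ring chlorines and the chlorovinyl group all on one face; diene 5 is made rather than bought; the catalyst antipode in step 4 is assigned from the Corey pre-transition-state model for 2-substituted enals (use the other antipode if the sense is opposite); BrCl in step 9 is used as a freshly prepared CH2Cl2 solution.

**Step 1**
Reactants: 1 prop-2-yn-1-ol
Product: 2 (Z)-3-chloro-2-methylprop-2-en-1-ol (Cl cis to CH2OH)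
Conditions: MeMgBr (2.5 equiv), CuI (10 mol %), THF/Et2O, 0 °C → rt; then NCS, −30 °C → rt
Reagents that add atoms: methylmagnesium bromide C[Mg]Br (CH3); N-chlorosuccinimide O=C1CCC(=O)N1Cl (Cl)
Why: Cu-catalysed anti-carbomagnesiation of the propargylic alkoxide (Duboudin–Jousseaume) gives a chelated (Z)-vinylmagnesium, which is chlorinated with retention.

**Step 2**
Reactants: 2 (Z)-3-chloro-2-methylprop-2-en-1-ol
Product: 3 (Z)-3-chloro-2-methylprop-2-enal
Conditions: MnO2, CH2Cl2, rt, dark; used directly as a solution
Reagents that add atoms: none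
Why: Neutral allylic oxidation with MnO2 keeps the kinetically set Z geometry (Cl cis to CHO).

**Step 3**
Reactants: 4 but-3-en-2-one (methyl vinyl ketone)
Product: 5 2-(tert-butyldimethylsilyloxy)buta-1,3-diene
Conditions: TBSOTf, Et3N, Et2O, 0 °C
Reagents that add atoms: TBSOTf CC(C)(C)[Si](C)(C)OS(=O)(=O)C(F)(F)F
Why: Soft enolisation and O-silylation of the methyl ketone gives the 2-silyloxydiene.

**Step 4**
Reactants: 3 (Z)-3-chloro-2-methylprop-2-enal; 5 2-(TBSO)buta-1,3-diene
Product: 6 (1R,6R)-4-(tert-butyldimethylsilyloxy)-6-chloro-1-methylcyclohex-3-ene-1-carbaldehyde (Cl cis to CHO)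
Conditions: (R)-o-tolyl-CBS oxazaborolidine·HNTf2 (Corey oxazaborolidinium, 20 mol %), CH2Cl2, −78 → −40 °C
Reagents that add atoms: none
Why: Catalytic enantioselective Diels–Alder; the silyloxy group directs "para" to the formyl-bearing carbon, suprafacial addition keeps Cl cis to CHO, and the (R)-catalyst exposes the Cα-Re face of the s-trans enal to give 1R,6R.

**Step 5**
Reactants: 6
Product: 7 tert-butyl{[(4R,5R)-5-chloro-4-[(E)-2-chloroethenyl]-4-methylcyclohex-1-en-1-yl]oxy}dimethylsilane
Conditions: CrCl2 (6 equiv), CHCl3, THF, 65 °C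
Reagents that add atoms: chloroform ClC(Cl)Cl (CHCl)
Why: Takai olefination gives the (E)-vinyl chloride from the non-enolisable aldehyde; the TBS enol ether and the secondary alkyl chloride are inert to Cr(II).

**Step 6**
Reactants: 7
Product: 8 (4R,5R)-5-chloro-4-[(E)-2-chloroethenyl]-4-methyl-2-methylidenecyclohexan-1-one
Conditions: Me2N=CH2+ I− (Eschenmoser's salt), CH2Cl2, rt; then MeI; then aq NaHCO3, 0 °C; used at once
Reagents that add atoms: Eschenmoser's salt C=[N+](C)C.[I-] (CH2)
Why: Mannich reaction at the nucleophilic carbon of the regiodefined silyl enol ether, then quaternisation and mild E1cB loss of Me3N, places the methylene on the correct α-carbon.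

**Step 7**
Reactants: 8
Product: 9 (1R,4R,5R)-5-chloro-4-[(E)-2-chloroethenyl]-4-methyl-2-methylidenecyclohexan-1-ol (OH trans to the ring Cl)
Conditions: (S)-Me-CBS (20 mol %), catecholborane, toluene, −78 °C
Reagents that add atoms: none
Why: Corey–Bakshi–Shibata 1,2-reduction with the alkenyl side acting as the large group gives the (R)-carbinol under reagent control, overriding the substrate preference for the equatorial alcohol.

**Step 8**
Reactants: 9
Product: 10 (1R,2R,4S)-2,4-dichloro-1-[(E)-2-chloroethenyl]-1-methyl-5-methylidenecyclohexane (the two ring Cl cis)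
Conditions: PPh3, Cl3CC(O)CCl3, CH2Cl2, 0 °C
Reagents that add atoms: hexachloroacetone ClC(Cl)(Cl)C(=O)C(Cl)(Cl)Cl (Cl)
Why: Appel-type chlorination of the allylic alcohol proceeds by SN2 with inversion and without allylic transposition, turning the axial OH into the equatorial Cl.

**Step 9**
Reactants: 10
Product: 11 violacene, (1R,2S,4R,5R)-1-(bromomethyl)-1,2,4-trichloro-5-[(E)-2-chloroethenyl]-5-methylcyclohexane
Conditions: BrCl (1.1 equiv, freshly prepared solution in CH2Cl2), CH2Cl2, −78 °C, dark
Reagents that add atoms: bromine monochloride ClBr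
Why: Electrophilic Markovnikov anti bromochlorination of the 1,1-disubstituted alkene with molecular BrCl, whose cation-like bromonium favours chloride at the tertiary carbon; Br+ adds to the CH2 terminus from the equatorial face (anti to the axial chlorovinyl group) and chloride opens the tertiary carbon axially, leaving CH2Br equatorial and the new Cl cis to the neighbouring Cl, while the electron-poor chlorovinyl group does not react.

**Compound list**
1 | prop-2-yn-1-ol | C#CCO | starting material
2 | (Z)-3-chloro-2-methylprop-2-en-1-ol | Cl/C=C(/C)CO | intermediate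
3 | (Z)-3-chloro-2-methylprop-2-enal | Cl/C=C(/C)C=O | intermediate
4 | but-3-en-2-one | CC(=O)C=C | starting material
5 | 2-(tert-butyldimethylsilyloxy)buta-1,3-diene | C=CC(=C)O[Si](C)(C)C(C)(C)C | intermediate
6 | (1R,6R)-4-(TBSO)-6-chloro-1-methylcyclohex-3-ene-1-carbaldehyde | C[C@]1(C=O)CC=C(O[Si](C)(C)C(C)(C)C)C[C@H]1Cl | intermediate
7 | tert-butyl{[(4R,5R)-5-chloro-4-[(E)-2-chloroethenyl]-4-methylcyclohex-1-en-1-yl]oxy}dimethylsilane | C[C@]1(/C=C/Cl)CC=C(O[Si](C)(C)C(C)(C)C)C[C@H]1Cl | intermediate
8 | (4R,5R)-5-chloro-4-[(E)-2-chloroethenyl]-4-methyl-2-methylidenecyclohexan-1-one | C[C@]1(/C=C/Cl)CC(=C)C(=O)C[C@H]1Cl | intermediate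
9 | (1R,4R,5R)-5-chloro-4-[(E)-2-chloroethenyl]-4-methyl-2-methylidenecyclohexan-1-ol | C[C@]1(/C=C/Cl)CC(=C)[C@H](O)C[C@H]1Cl | intermediate
10 | (1R,2R,4S)-2,4-dichloro-1-[(E)-2-chloroethenyl]-1-methyl-5-methylidenecyclohexane | C[C@]1(/C=C/Cl)CC(=C)[C@@H](Cl)C[C@H]1Cl | intermediate
11 | violacene, (1R,2S,4R,5R)-1-(bromomethyl)-1,2,4-trichloro-5-[(E)-2-chloroethenyl]-5-methylcyclohexane | C[C@]1(/C=C/Cl)C[C@](Cl)(CBr)[C@@H](Cl)C[C@H]1Cl | target

**Totals**
Total steps: 9. Longest linear sequence: 8 (steps 1, 2, 4, 5, 6, 7, 8, 9).

**Three steps most likely to fail**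
- **Step 4 (Diels–Alder).** The Z-β-chloro enal may react slowly, isomerise to E, or give poor ee or the opposite sense. Fallback: run the cycloaddition racemically (thermal or Me2AlCl) and take racemic 8 into the reagent-controlled CBS reduction; the two enantiomers then give diastereomeric alcohols, and (1R,4R,5R)-9 is separated by chromatography.
- **Step 6 (α-methylenation).** The ketone has a β-chloride that can be lost by E1cB, and exo-methylene enones dimerise. Fallback: avoid the ketone by using 3-methyl-2-(TBSO)buta-1,3-diene (from 3-methylbut-3-en-2-one) in the Diels–Alder. After Takai olefination, convert the enol ether to the enol triflate (CsF, PhNTf2), reduce it (Pd(OAc)2/PPh3, HCO2H, Bu3N) to the 1-methylcyclohexene, epoxidise, and isomerise the epoxide with Et2AlTMP to reach allylic alcohol 9 (Mitsunobu inversion if the carbinol epimer forms).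
- **Step 9 (bromochlorination).** Regio- or facial selectivity at the tertiary carbon may be poor, since it is flanked by a C–Cl and the axial chlorovinyl group. Fallback: epoxidise 10 from the equatorial face (mCPBA or DMDO), open the spiro-epoxide at the tertiary carbon with chloride and inversion (TiCl4, −78 °C), then convert the primary alcohol to the bromide (CBr4, PPh3).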